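If a fixed amount of a catalyst charge is lost before it works and the rate follows what remains, a larger charge gains more than in proportion, and the excess tells the amount.

| flask | substrate | free catalyst | time |
|---|---|---|---|
| dawn | 0.0500 M | 0.00400 M |  |
| spring | 0.0250 M | 0.00400 M |  |
| noon | 0.0500 M | 0.00800 M |  |
| winter | 0.0750 M | 0.00400 M |  |
| dusk | 0.0500 M | 0.0180 M | 8.6 min |

- dawn run (time / min: [target] / M): 0.34: 0.00153; 0.65: 0.00246; 1.2: 0.00467; 2.4: 0.00835; 4.5: 0.01505; 8.6: 0.02425
- spring run (time / min: [target] / M): 0.34: 0.00138; 0.65: 0.00263; 1.2: 0.00383; 2.4: 0.00782; 4.5: 0.01298; 8.6: 0.01970
- noon run (time / min: [target] / M): 0.34: 0.00279; 0.65: 0.00573; 1.2: 0.00969; 2.4: 0.01867; 4.5: 0.03172; 8.6: 0.04427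
- winter run (time / min: [target] / M): 0.34: 0.00147; 0.65: 0.00243; 1.2: 0.00477; 2.4: 0.00901; 4.5: 0.01569; 8.6: 0.02533

(readings scatter by 2 × 10⁻⁴ M)

* the power of [free catalyst] that the first rate follows, about the charge of the dawn run; measure it at two percent of substrate made into target
* the power of [substrate] that the first rate follows, about the charge of the dawn run; measure it at two percent of substrate made into target (one fixed amount of target, the same in the runs compared)
* the spring run starts with 0.0250 M less of substrate than the dawn run, and with no target. Compared where both hold the same amount of substrate, once fifteen percent of what the spring run was charged with has turned into target, is the spring run faster, slower or alike (within a tenth)?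
* target in the dusk run at 8.6 min, as a share of the substrate charged

- Overall: substrate -> target, with free catalyst as catalyst.
- Constant volume, constant temperature.
- A reading of a species includes what of it is bound.
- An order is taken over about fifteen percent of the charge, up and down.

I compared the noon and dawn runs at one moment, 2.4 min: noon held 2.24 times the target of dawn, more than its 2.00 times the free catalyst. The dawn reading there carries a scatter of 2.40%. Taking the target made by then as proportional to the charge of free catalyst less a fixed loss, I solved for the lost share, the part of the dawn charge of free catalyst that does no work, and read 19.1%. A working part of that kind follows the charge with the power one over one minus the share, so I reckoned the catalyst order at 1.24. The comparison drifted: by 8.6 min the ratio of noon to dawn had fallen to 1.83, with the noon target at 88.5% of the substrate charged.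

The forecast gave 1.05 for the catalyst order, 0.1 for the substrate order, faster for the spring run and 99% for dusk, saying “conversion is essentially complete”. My order stood above its figure. Its dusk figure is what a power-law view gives.

The simulation gave 1.3 for the catalyst order, 0.082 for the substrate order, faster for the spring run and 87.1% for dusk.

    free catalyst + substrate ⇌ catalyst-substrate complex, settled at all times (269.0 /M)
    catalyst-substrate complex ⇌ target + free catalyst (1.356 /min, 17.22 /M/min)
    catalyst-substrate complex → spent catalyst + substrate (0.08460 /min)
    free catalyst + impurity → spent catalyst

My reckoned loss is 9.54% of the free catalyst charged to the noon run, and the dawn run took 2.41 times as long as the noon run to turn a quarter of its substrate. In the dusk run my reckoned loss comes to 4.24% of the free catalyst charged; impurity took its amount at once at the start (catalyst poisoning). Afterwards in dusk, complex went on to target, target and free catalyst returned to complex, and complex gave spent catalyst, and at 8.6 min target stood at 87.1% of the substrate charged, below the noon reading of 88.5%.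

(The numbers in the tables come from a simulation with made-up constants; scatter was added.)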